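**Retrosynthetic overview**

1. The target is a robinetinidol unit (upper; 2R,3S,4S) joined through its C4 to C2' of the pyrogallol ring B of a leucorobinetinidin unit (lower; 2R,3S,4R); the last operation is global desilylation of the nona-silyl ether 16.
2. Key disconnection: lower ring C is cut at O1–C2 and at C4a–C4, which returns the resorcinol monosilyl ether 13 (lower ring A: phenolic oxygen O1 and its ortho carbon C4a) and the (2R,3S)-epoxy aldehyde 11 (C4 = formyl carbon, C3–C2 = trans-epoxide).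
3. Enabling feature: in lower ring C the carbinol carbon C4 sits ortho to the ring-A oxygen O1 and para to the 7-oxygen, C3 carries oxygen, and C2 is benzylic to the electron-rich pyrogallol ring B; the C2–C3–C4 chain is therefore a latent 2,3-epoxy aldehyde and O1/C4a a latent ambident metal phenolate.
4. 11 comes from aryl bromide 7 by vinylogous formylation and aminocatalytic epoxidation; the interflavan bond (upper C4–lower C2') is made earlier by acid-catalysed Friedel–Crafts coupling of the silylated flavan-4-ol 3 (from (+)-dihydrorobinetin 1) with free 5-bromopyrogallol 4, the only phenolic nucleophile present.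
5. Ring order: upper rings A, B and C and the central pyrogallol ring are bought intact, lower ring A comes from resorcinol, and lower ring C is the only ring formed (step 8, last ring-forming event).

Key step: step 8

Assumption: (+)-dihydrorobinetin (2R,3R) and 5-bromopyrogallol are taken as commercial; TBS = tert-butyldimethylsilyl; flavan numbering is used for both units.

**Route**

Step 1
Reactants: 1 (+)-dihydrorobinetin
Product: 2 pentakis-O-TBS (+)-dihydrorobinetin
Conditions: TBSOTf (7 equiv), 2,6-lutidine (10 equiv), CH2Cl2–MeCN (4:1), −20 to 0 °C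
Reagents that add atoms: tert-butyldimethylsilyl trifluoromethanesulfonate, CC(C)(C)[Si](C)(C)OS(=O)(=O)C(F)(F)F
Why: Silyl ether formation with a silyl triflate and a hindered pyridine base should cover the four phenols and the secondary 3-hydroxyl in one pass, while 2,6-lutidine at low temperature is too weak a base to enolise the C4 ketone, so C2 and C3 are not touched and the 3-oxygen is masked before it could compete for the benzylic epoxide carbon later on.

Step 2
Reactants: 2 pentakis-O-TBS (+)-dihydrorobinetin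
Product: 3 (2R,3S,4R)-3,7-bis(TBS-oxy)-2-[3,4,5-tris(TBS-oxy)phenyl]chroman-4-ol
Conditions: NaBH4 (2 equiv), THF–EtOH (1:1), −10 to 0 °C; pH 7 phosphate buffer
Reagents that add atoms: none
Why: NaBH4 reduction of a 2,3-trans-dihydroflavonol ether, in which hydride should add to the C4 carbonyl along the axial trajectory of the half-chair that holds the 2-aryl and 3-silyloxy groups equatorial and so give mainly the equatorial (4R, 3,4-trans) alcohol, although the configuration at C4 is of no consequence because this centre is ionised in step 3.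

Step 3
Reactants: 3 pentakis-O-TBS flavan-4-ol; 4 5-bromopyrogallol (5 equiv)
Product: 6 (2R,3S,4S)-4-(6-bromo-2,3,4-trihydroxyphenyl)-3,7-bis(TBS-oxy)-2-[3,4,5-tris(TBS-oxy)phenyl]chromane, via benzylic C4 cation 5 (not isolated)
Conditions: TsOH·H2O (10 mol%), CH2Cl2–(CF3)2CHOH (2:1), −20 to 0 °C, N2; NaHCO3; chromatography
Reagents that add atoms: none
Why: Acid-catalysed dehydrative Friedel–Crafts alkylation of the flavan-4-ol type, in which ionisation of the 4-hydroxyl (assisted by the para 7-silyloxy group, the ortho ring oxygen and the ionising fluoroalcohol) gives cation 5, which the excess bromopyrogallol should capture at its only free kind of ring position (C4 and C6 are equivalent, each ortho and para to hydroxyls) from the face anti to the bulky 3-silyloxy group, setting the 3,4-trans (4S) aryl group, while the silylated rings of the electrophile are much poorer nucleophiles than free 4.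

Step 4
Reactants: 6 bromopyrogallol adduct
Product: 7 octakis-O-TBS aryl bromide
Conditions: TBSOTf (4.5 equiv), 2,6-lutidine (6 equiv), CH2Cl2, 0 °C to rt
Reagents that add atoms: tert-butyldimethylsilyl trifluoromethanesulfonate, CC(C)(C)[Si](C)(C)OS(=O)(=O)C(F)(F)F
Why: Silyl ether formation with a silyl triflate, which should cap the three pyrogallol hydroxyls including the hindered one next to the chromanyl group, so that no acidic proton meets t-BuLi in step 5 and no free phenol other than that of 13 meets the magnesium template in step 8.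

Step 5
Reactants: 7 octakis-O-TBS aryl bromide
Product: 10 (E)-3-arylprop-2-enal, via aryllithium 8 (not isolated), via lithium alkoxide adduct 9 (not isolated)
Conditions: t-BuLi (2.1 equiv), THF, −78 °C; 3-(dimethylamino)acrolein (1.5 equiv), −78 to 0 °C; AcOH–H2O, rt
Reagents that add atoms: 3-(dimethylamino)acrolein, CN(C)/C=C/C=O
Why: Bromine–lithium exchange followed by vinylogous formylation, in which aryllithium 8 (no silyloxy group ortho to the carbanion, so no silyl migration is expected) adds to the carbonyl of the vinylogous formamide and mild acid converts adduct 9 into the thermodynamically favoured (E)-enal with loss of dimethylamine.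

Step 6
Reactants: 10 (E)-enal
Product: 11 (2R,3S)-trans-epoxy aldehyde
Conditions: (R)-2-{bis[3,5-bis(trifluoromethyl)phenyl](trimethylsilyloxy)methyl}pyrrolidine (15 mol%), 35% aq. H2O2 (1.5 equiv), CH2Cl2, rt; used crude
Reagents that add atoms: hydrogen peroxide, OO
Why: Aminocatalytic Weitz–Scheffer-type epoxidation of an enal, in which the E-iminium ion should take up hydrogen peroxide at the beta carbon on the face remote from the silyloxydiarylmethyl group and the resulting enamine closes onto the peroxide oxygen to give the trans-epoxide, so that the catalyst and not the remote upper unit sets both epoxide carbons (the antipodal catalyst gives the antipodal epoxide, so the sense can be chosen).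

Step 7
Reactants: 12 resorcinol (3 equiv)
Product: 13 3-(tert-butyldimethylsilyloxy)phenol
Conditions: TBSCl (1.0 equiv), imidazole (1.2 equiv), DMF, 0 °C to rt
Reagents that add atoms: tert-butyldimethylsilyl chloride, CC(C)(C)[Si](C)(C)Cl
Why: Statistical monosilylation of a symmetrical diphenol, which with resorcinol in excess should stop largely at the monoether, separable from recovered resorcinol and a little bis-ether by chromatography.

Step 8
Reactants: 11 (2R,3S)-epoxy aldehyde; 13 3-(tert-butyldimethylsilyloxy)phenol (2.2 equiv)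
Product: 16 nona-O-TBS ether of the target (lower 3,4-diol free), via magnesium bis(aryloxide) 14 (not isolated), via magnesium-chelated epoxy alcohol 15 (not isolated)
Conditions: 13, Mg(n-Bu)2 (1.1 equiv), CH2Cl2–toluene, 0 °C; then 11, −40 to 0 °C; then Ti(OiPr)4 (1.5 equiv), 0 °C to rt; aq. NaH2PO4/Na2HPO4 buffer (pH 7), filtration
Reagents that add atoms: none
Why: Proposed new method: the halide-free magnesium bis(aryloxide) 14 should bind the aldehyde oxygen of 11 and deliver the ring-A carbon ortho to its phenolate oxygen to the formyl carbon through a six-membered metal-bridged transition state (closest known type: ortho-specific hydroxyalkylation of magnesium phenolates with alpha-oxygenated aldehydes), and the phenolate oxygen of chelate 15 then opens the neighbouring epoxide at its benzylic carbon once Ti(OiPr)4 is added (closest known types: Ti(OiPr)4-mediated C3-selective opening of 2,3-epoxy alcohols and the 6-endo closure of 2'-hydroxychalcone epoxides). Lower ring C is closed by a 6-endo-tet epoxide opening (O1–C2) that follows the intermolecular C4a–C4 bond formation. C4 should be set by chelation control: divalent magnesium held between the aldehyde and epoxide oxygens fixes the carbonyl syn to the C3–O bond, the arene enters from the side of the C3 hydrogen and away from the other epoxide carbon, and the syn epoxy alcohol results, which becomes the 3,4-trans diol (4R). C2 is set by inversion at the benzylic epoxide carbon, so the (2R,3S)-trans-epoxide gives the 2,3-trans ring with 2R, and C3 is carried over from the epoxide unchanged. The step needs ortho-C-attack rather than para- or O-attack, and at the position para to the silyloxy group (secured by the metal template, the non-coordinating solvent and the bulk of the silyl ether), syn rather than anti addition (secured by the halide-free chelating magnesium centre), and 6-endo rather than 5-exo opening (secured by the para-silyloxy-activated benzylic carbon and by tetravalent titanium bridging the C4 alkoxide and the epoxide oxygen). The silylated upper 3-oxygen cannot compete for the benzylic carbon, and the product equals 11 plus 13 with no atom lost.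

Step 9
Reactants: 16 nona-O-TBS ether
Product: 17 target (CNP0205451.4)
Conditions: n-Bu4NF (14 equiv), AcOH (14 equiv), THF, 0 °C to rt, argon, dark; Sephadex LH-20
Reagents that add atoms: none
Why: Fluoride-mediated silyl ether cleavage under acetic acid buffering should release the eight phenols and the upper 3-hydroxyl without ionising the acid-labile benzylic 4-hydroxyl of the lower unit or exposing the pyrogallol rings to base and air, and no stereocentre is touched.

**Compound list**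

1 | (+)-dihydrorobinetin, (2R,3R)-3,7-dihydroxy-2-(3,4,5-trihydroxyphenyl)chroman-4-one | Oc1ccc2c(c1)O[C@H](c1cc(O)c(O)c(O)c1)[C@@H](O)C2=O | starting material

2 | pentakis-O-TBS (+)-dihydrorobinetin, (2R,3R)-3,7-bis(TBS-oxy)-2-[3,4,5-tris(TBS-oxy)phenyl]chroman-4-one | CC(C)(C)[Si](C)(C)Oc1ccc2c(c1)O[C@H](c1cc(O[Si](C)(C)C(C)(C)C)c(O[Si](C)(C)C(C)(C)C)c(O[Si](C)(C)C(C)(C)C)c1)[C@@H](O[Si](C)(C)C(C)(C)C)C2=O | intermediate

3 | (2R,3S,4R)-3,7-bis(TBS-oxy)-2-[3,4,5-tris(TBS-oxy)phenyl]chroman-4-ol (2,3-trans-3,4-trans) | CC(C)(C)[Si](C)(C)Oc1ccc2c(c1)O[C@H](c1cc(O[Si](C)(C)C(C)(C)C)c(O[Si](C)(C)C(C)(C)C)c(O[Si](C)(C)C(C)(C)C)c1)[C@@H](O[Si](C)(C)C(C)(C)C)[C@@H]2O | intermediate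

4 | 5-bromopyrogallol (5-bromobenzene-1,2,3-triol) | Oc1cc(Br)cc(O)c1O | starting material

5 | (2R,3S)-3,7-bis(TBS-oxy)-2-[3,4,5-tris(TBS-oxy)phenyl]chroman-4-ylium (benzylic C4 cation) | CC(C)(C)[Si](C)(C)Oc1ccc2c(c1)O[C@H](c1cc(O[Si](C)(C)C(C)(C)C)c(O[Si](C)(C)C(C)(C)C)c(O[Si](C)(C)C(C)(C)C)c1)[C@@H](O[Si](C)(C)C(C)(C)C)[CH+]2 | intermediate

6 | (2R,3S,4S)-4-(6-bromo-2,3,4-trihydroxyphenyl)-3,7-bis(TBS-oxy)-2-[3,4,5-tris(TBS-oxy)phenyl]chromane (2,3-trans-3,4-trans) | CC(C)(C)[Si](C)(C)Oc1ccc2c(c1)O[C@H](c1cc(O[Si](C)(C)C(C)(C)C)c(O[Si](C)(C)C(C)(C)C)c(O[Si](C)(C)C(C)(C)C)c1)[C@@H](O[Si](C)(C)C(C)(C)C)[C@@H]2c1c(Br)cc(O)c(O)c1O | intermediate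

7 | octakis-O-TBS aryl bromide: (2R,3S,4S)-4-[6-bromo-2,3,4-tris(TBS-oxy)phenyl]-3,7-bis(TBS-oxy)-2-[3,4,5-tris(TBS-oxy)phenyl]chromane | CC(C)(C)[Si](C)(C)Oc1ccc2c(c1)O[C@H](c1cc(O[Si](C)(C)C(C)(C)C)c(O[Si](C)(C)C(C)(C)C)c(O[Si](C)(C)C(C)(C)C)c1)[C@@H](O[Si](C)(C)C(C)(C)C)[C@@H]2c1c(Br)cc(O[Si](C)(C)C(C)(C)C)c(O[Si](C)(C)C(C)(C)C)c1O[Si](C)(C)C(C)(C)C | intermediate

8 | aryllithium from 7 (lithium in place of bromine) | CC(C)(C)[Si](C)(C)Oc1ccc2c(c1)O[C@H](c1cc(O[Si](C)(C)C(C)(C)C)c(O[Si](C)(C)C(C)(C)C)c(O[Si](C)(C)C(C)(C)C)c1)[C@@H](O[Si](C)(C)C(C)(C)C)[C@@H]2c1c([Li])cc(O[Si](C)(C)C(C)(C)C)c(O[Si](C)(C)C(C)(C)C)c1O[Si](C)(C)C(C)(C)C | intermediate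

9 | lithium (E)-1-aryl-3-(dimethylamino)prop-2-en-1-olate adduct of 8 (carbinol carbon unassigned) | CC(C)(C)[Si](C)(C)Oc1ccc2c(c1)O[C@H](c1cc(O[Si](C)(C)C(C)(C)C)c(O[Si](C)(C)C(C)(C)C)c(O[Si](C)(C)C(C)(C)C)c1)[C@@H](O[Si](C)(C)C(C)(C)C)[C@@H]2c1c(C(O[Li])/C=C/N(C)C)cc(O[Si](C)(C)C(C)(C)C)c(O[Si](C)(C)C(C)(C)C)c1O[Si](C)(C)C(C)(C)C | intermediate

10 | (E)-3-{2-[(2R,3S,4S)-3,7-bis(TBS-oxy)-2-[3,4,5-tris(TBS-oxy)phenyl]chroman-4-yl]-3,4,5-tris(TBS-oxy)phenyl}prop-2-enal | CC(C)(C)[Si](C)(C)Oc1ccc2c(c1)O[C@H](c1cc(O[Si](C)(C)C(C)(C)C)c(O[Si](C)(C)C(C)(C)C)c(O[Si](C)(C)C(C)(C)C)c1)[C@@H](O[Si](C)(C)C(C)(C)C)[C@@H]2c1c(/C=C/C=O)cc(O[Si](C)(C)C(C)(C)C)c(O[Si](C)(C)C(C)(C)C)c1O[Si](C)(C)C(C)(C)C | intermediate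

11 | (2R,3S)-3-{2-[(2R,3S,4S)-3,7-bis(TBS-oxy)-2-[3,4,5-tris(TBS-oxy)phenyl]chroman-4-yl]-3,4,5-tris(TBS-oxy)phenyl}oxirane-2-carbaldehyde (trans-epoxide) | CC(C)(C)[Si](C)(C)Oc1ccc2c(c1)O[C@H](c1cc(O[Si](C)(C)C(C)(C)C)c(O[Si](C)(C)C(C)(C)C)c(O[Si](C)(C)C(C)(C)C)c1)[C@@H](O[Si](C)(C)C(C)(C)C)[C@@H]2c1c([C@@H]3O[C@H]3C=O)cc(O[Si](C)(C)C(C)(C)C)c(O[Si](C)(C)C(C)(C)C)c1O[Si](C)(C)C(C)(C)C | intermediate

12 | resorcinol | Oc1cccc(O)c1 | starting material

13 | 3-(tert-butyldimethylsilyloxy)phenol | CC(C)(C)[Si](C)(C)Oc1cccc(O)c1 | intermediate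

14 | magnesium bis[3-(tert-butyldimethylsilyloxy)phenolate], Mg(OAr)2 | CC(C)(C)[Si](C)(C)Oc1cccc(c1)O[Mg]Oc1cccc(O[Si](C)(C)C(C)(C)C)c1 | intermediate

15 | magnesium chelate (ring-A phenolate oxygen and C4 alkoxide on one magnesium) of the syn epoxy alcohol from 11 and 13; C4 as in 16, epoxide unchanged | CC(C)(C)[Si](C)(C)Oc1ccc2c(c1)O[C@H](c1cc(O[Si](C)(C)C(C)(C)C)c(O[Si](C)(C)C(C)(C)C)c(O[Si](C)(C)C(C)(C)C)c1)[C@@H](O[Si](C)(C)C(C)(C)C)[C@@H]2c1c([C@@H]3O[C@H]3[C@@H]4O[Mg]Oc5cc(O[Si](C)(C)C(C)(C)C)ccc45)cc(O[Si](C)(C)C(C)(C)C)c(O[Si](C)(C)C(C)(C)C)c1O[Si](C)(C)C(C)(C)C | intermediate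

16 | (2R,3S,4R)-2-{2-[(2R,3S,4S)-3,7-bis(TBS-oxy)-2-[3,4,5-tris(TBS-oxy)phenyl]chroman-4-yl]-3,4,5-tris(TBS-oxy)phenyl}-7-(TBS-oxy)chromane-3,4-diol | CC(C)(C)[Si](C)(C)Oc1ccc2c(c1)O[C@H](c1cc(O[Si](C)(C)C(C)(C)C)c(O[Si](C)(C)C(C)(C)C)c(O[Si](C)(C)C(C)(C)C)c1)[C@@H](O[Si](C)(C)C(C)(C)C)[C@@H]2c1c([C@H]2Oc3cc(O[Si](C)(C)C(C)(C)C)ccc3[C@@H](O)[C@@H]2O)cc(O[Si](C)(C)C(C)(C)C)c(O[Si](C)(C)C(C)(C)C)c1O[Si](C)(C)C(C)(C)C | intermediate

17 | CNP0205451.4, (2R,3S,4R)-2-{2-[(2R,3S,4S)-3,7-dihydroxy-2-(3,4,5-trihydroxyphenyl)chroman-4-yl]-3,4,5-trihydroxyphenyl}chromane-3,4,7-triol | Oc1ccc2c(c1)O[C@H](c1cc(O)c(O)c(O)c1)[C@@H](O)[C@@H]2c1c([C@H]2Oc3cc(O)ccc3[C@@H](O)[C@@H]2O)cc(O)c(O)c1O | target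

**Totals and risks**

Total step count: 9. Longest linear sequence: 8 steps (steps 1, 2, 3, 4, 5, 6, 8, 9 from 1); step 7 is a one-step branch.

Steps most likely to fail:

Step 8. The addition may follow the non-chelated (Felkin-type) course and give the C4 epimer, the epoxide may open in the 5-exo mode, or the salicyl-type alkoxide may ionise to an ortho-quinone methide that is intercepted by a second phenolate. The fallback builds lower ring C stepwise at the ketone oxidation level with known reactions and sets out from 11. 2-Bromo-5-(tert-butyldimethylsilyloxy)phenol F1 (from 4-bromoresorcinol, TBSCl, imidazole) is converted with n-BuLi (2.1 equiv, THF, −78 °C) into the dilithio species F2, which adds to the aldehyde of 11 to give the epoxy alcohol F3 as a mixture at the carbinol carbon. MnO2 (CH2Cl2) oxidises the benzylic carbinol to the 2'-hydroxychalcone-type epoxy ketone F4. Et3N in CH2Cl2–EtOH closes the pyranone ring by the 6-endo phenolate opening at the benzylic carbon known from the Algar–Flynn–Oyamada manifold, giving the 2,3-trans-dihydroflavonol F5. NaBH4 (THF–EtOH, 0 °C) then sets the 3,4-trans diol as in step 2, and the route is rejoined at 16.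

Step 3. Capture of the cation at the hindered, bromine-flanked position of 4 may be slow, so that elimination to the flav-3-ene, acid-induced loss of silyl groups or attack syn to the 3-silyloxy group takes over. The fallback couples the unprotected partners in water–ethanol and protects afterwards; it sets out from 1. NaBH4 (EtOH, 0 °C to rt) gives (+)-leucorobinetinidin F6. 0.1 M HCl in H2O–EtOH (1:1, rt, N2) with excess 4 gives the free 3,4-trans bromopyrogallol adduct F7, the free 7-hydroxyl making the cation form readily and the excess of 4 suppressing self-condensation. TBSCl and imidazole in DMF silylate the seven phenols to the heptakis-O-TBS ether F8, and TBSOTf with 2,6-lutidine (CH2Cl2, 0 °C) then caps the hindered 3-hydroxyl, which rejoins the route at 7.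

Step 6. Iminium formation with the hindered, electron-rich enal may be too slow, the epoxy aldehyde may decompose during a long reaction, or the upper unit may erode the facial control of the catalyst. The fallback makes the epoxide at the alcohol oxidation level and sets out from 10. Luche reduction (NaBH4, CeCl3·7H2O, MeOH–THF, 0 °C) gives the (E)-allylic alcohol F9; Sharpless asymmetric epoxidation (Ti(OiPr)4, L-(+)-diethyl tartrate, t-BuOOH, 4 Å molecular sieves, CH2Cl2, −20 °C) gives the (2S,3S)-epoxy alcohol F10; Dess–Martin oxidation (NaHCO3, CH2Cl2) returns to the route at 11.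

Further compounds

F1 | step 8 | 2-bromo-5-(tert-butyldimethylsilyloxy)phenol | Oc1cc(O[Si](C)(C)C(C)(C)C)ccc1Br

F2 | step 8 | lithium 2-lithio-5-(tert-butyldimethylsilyloxy)phenolate | [Li]Oc1cc(O[Si](C)(C)C(C)(C)C)ccc1[Li]

F3 | step 8 | epoxy alcohol from 11 and F2: [2-hydroxy-4-(TBS-oxy)phenyl][(2S,3S)-3-aryloxiran-2-yl]methanol, both carbinol epimers | CC(C)(C)[Si](C)(C)Oc1ccc2c(c1)O[C@H](c1cc(O[Si](C)(C)C(C)(C)C)c(O[Si](C)(C)C(C)(C)C)c(O[Si](C)(C)C(C)(C)C)c1)[C@@H](O[Si](C)(C)C(C)(C)C)[C@@H]2c1c([C@@H]3O[C@H]3C(O)c4ccc(O[Si](C)(C)C(C)(C)C)cc4O)cc(O[Si](C)(C)C(C)(C)C)c(O[Si](C)(C)C(C)(C)C)c1O[Si](C)(C)C(C)(C)C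

F4 | step 8 | epoxy ketone (2'-hydroxychalcone epoxide type): [2-hydroxy-4-(TBS-oxy)phenyl] (2R,3S)-3-aryloxiran-2-yl ketone | CC(C)(C)[Si](C)(C)Oc1ccc2c(c1)O[C@H](c1cc(O[Si](C)(C)C(C)(C)C)c(O[Si](C)(C)C(C)(C)C)c(O[Si](C)(C)C(C)(C)C)c1)[C@@H](O[Si](C)(C)C(C)(C)C)[C@@H]2c1c([C@@H]3O[C@H]3C(=O)c4ccc(O[Si](C)(C)C(C)(C)C)cc4O)cc(O[Si](C)(C)C(C)(C)C)c(O[Si](C)(C)C(C)(C)C)c1O[Si](C)(C)C(C)(C)C

F5 | step 8 | nona-O-TBS dihydroflavonol: (2R,3R)-3-hydroxy-7-(TBS-oxy)-2-aryl-chroman-4-one with the upper unit as in 16 | CC(C)(C)[Si](C)(C)Oc1ccc2c(c1)O[C@H](c1cc(O[Si](C)(C)C(C)(C)C)c(O[Si](C)(C)C(C)(C)C)c(O[Si](C)(C)C(C)(C)C)c1)[C@@H](O[Si](C)(C)C(C)(C)C)[C@@H]2c1c([C@H]2Oc3cc(O[Si](C)(C)C(C)(C)C)ccc3C(=O)[C@@H]2O)cc(O[Si](C)(C)C(C)(C)C)c(O[Si](C)(C)C(C)(C)C)c1O[Si](C)(C)C(C)(C)C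

F6 | step 3 | (+)-leucorobinetinidin, (2R,3S,4R)-2-(3,4,5-trihydroxyphenyl)chromane-3,4,7-triol | Oc1ccc2c(c1)O[C@H](c1cc(O)c(O)c(O)c1)[C@@H](O)[C@@H]2O

F7 | step 3 | (2R,3S,4S)-4-(6-bromo-2,3,4-trihydroxyphenyl)-2-(3,4,5-trihydroxyphenyl)chromane-3,7-diol | Oc1ccc2c(c1)O[C@H](c1cc(O)c(O)c(O)c1)[C@@H](O)[C@@H]2c1c(Br)cc(O)c(O)c1O

F8 | step 3 | heptakis-O-TBS ether of F7 with free 3-hydroxyl | CC(C)(C)[Si](C)(C)Oc1ccc2c(c1)O[C@H](c1cc(O[Si](C)(C)C(C)(C)C)c(O[Si](C)(C)C(C)(C)C)c(O[Si](C)(C)C(C)(C)C)c1)[C@@H](O)[C@@H]2c1c(Br)cc(O[Si](C)(C)C(C)(C)C)c(O[Si](C)(C)C(C)(C)C)c1O[Si](C)(C)C(C)(C)C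

F9 | step 6 | (E)-allylic alcohol from 10 | CC(C)(C)[Si](C)(C)Oc1ccc2c(c1)O[C@H](c1cc(O[Si](C)(C)C(C)(C)C)c(O[Si](C)(C)C(C)(C)C)c(O[Si](C)(C)C(C)(C)C)c1)[C@@H](O[Si](C)(C)C(C)(C)C)[C@@H]2c1c(/C=C/CO)cc(O[Si](C)(C)C(C)(C)C)c(O[Si](C)(C)C(C)(C)C)c1O[Si](C)(C)C(C)(C)C

F10 | step 6 | (2S,3S)-epoxy alcohol (trans) | CC(C)(C)[Si](C)(C)Oc1ccc2c(c1)O[C@H](c1cc(O[Si](C)(C)C(C)(C)C)c(O[Si](C)(C)C(C)(C)C)c(O[Si](C)(C)C(C)(C)C)c1)[C@@H](O[Si](C)(C)C(C)(C)C)[C@@H]2c1c([C@@H]3O[C@H]3CO)cc(O[Si](C)(C)C(C)(C)C)c(O[Si](C)(C)C(C)(C)C)c1O[Si](C)(C)C(C)(C)C
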